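The strategy rests on C4. In each flavan half it is a bare CH2 between the C3 carbinol and the phloroglucinol carbon C4a of ring A (A'), which is what remains when an electron-rich arene opens a monosubstituted oxirane at its CH2 end. Both C4–C4a bonds are cut together, opening rings C and C' to a biaryl with two (aryloxy)(oxiranyl)methyl arms.
The two O1–C2 ether bonds go back to 3,5-bis(benzyloxy)phenol and erythro epoxy alcohols (Mitsunobu, inversion at C2). C3 comes from a matched Sharpless epoxidation, and C2 from a CBS reduction of a bis(aryl vinyl ketone) made from a biaryl dialdehyde and vinylmagnesium bromide.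
The B–B' bond comes from a Suzuki–Miyaura coupling of the two ortho-brominated benzyloxybenzaldehydes, the catechol partner as its pinacol boronate.
Ring order: B and B' are joined first, A and A' are attached as aryl ethers, C and C' close together in the penultimate step, and the nine benzyl ethers are removed last.

Key step: step 11

Assumption: the target string fixes only the four carbon stereocentres (C2 and C3 of both halves, all R) and leaves the hindered B–B' axis undefined, so the axis is not controlled, compounds 6 and 8–16 are drawn without an axial descriptor, and separable atropisomers would be parted by chromatography at 15.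

Step 1
Reactants: 1 3,4-bis(benzyloxy)benzaldehyde
Product: 2 4,5-bis(benzyloxy)-2-bromobenzaldehyde
Conditions: Br2 (1.05 equiv), NaOAc, AcOH, rt
Reagents that add atoms: bromine, BrBr
Why: Electrophilic aromatic bromination should go to the position para to the 3-benzyloxy group, the only activated and unhindered site (as with veratraldehyde), while acetate buffers the HBr so that the benzyl ethers survive.

Step 2
Reactants: 2 4,5-bis(benzyloxy)-2-bromobenzaldehyde
Product: 3 4,5-bis(benzyloxy)-2-(4,4,5,5-tetramethyl-1,3,2-dioxaborolan-2-yl)benzaldehyde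
Conditions: B2pin2, PdCl2(dppf) (5 mol %), KOAc, 1,4-dioxane, 85 °C
Reagents that add atoms: bis(pinacolato)diboron, CC1(C)OB(OC1(C)C)B1OC(C)(C)C(C)(C)O1
Why: Miyaura borylation with the weak base KOAc exchanges the aryl bromide for a pinacol boronate without touching the aldehyde or the benzyl ethers.

Step 3
Reactants: 4 3,4,5-tris(benzyloxy)benzaldehyde
Product: 5 3,4,5-tris(benzyloxy)-2-bromobenzaldehyde
Conditions: NBS (1.05 equiv), DMF, 0 °C to rt, dark
Reagents that add atoms: N-bromosuccinimide, O=C1CCC(=O)N1Br
Why: Electrophilic bromination with NBS in a polar solvent should hit one of the two equivalent free ring positions (ortho and para to benzyloxy groups), and exclusion of light suppresses radical attack on the benzylic CH2 groups.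

Step 4
Reactants: 3 4,5-bis(benzyloxy)-2-(pinacolboryl)benzaldehyde; 5 3,4,5-tris(benzyloxy)-2-bromobenzaldehyde
Product: 6 4,4',5,5',6-pentakis(benzyloxy)biphenyl-2,2'-dicarbaldehyde (ring B = dibenzyloxy ring, ring B' = tribenzyloxy ring)
Conditions: Pd(OAc)2 (5 mol %), SPhos (10 mol %), K3PO4, toluene/H2O (10:1), 90 °C
Reagents that add atoms: none
Why: Suzuki–Miyaura coupling in which SPhos-ligated zerovalent palladium copes with the doubly ortho-flanked bromide 5 and with reductive elimination to a tri-ortho-substituted biaryl, boron sitting on the less hindered partner and both aldehydes being inert.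

Step 5
Reactants: 6 biaryl dialdehyde; 7 vinylmagnesium bromide (two equivalents incorporated)
Product: 8 1,1'-[4,4',5,5',6-pentakis(benzyloxy)biphenyl-2,2'-diyl]bis(prop-2-en-1-ol), mixture of carbinol stereoisomers
Conditions: 7 (4 equiv), THF, −78 to 0 °C; sat. aq NH4Cl
Reagents that add atoms: none
Why: Twofold Grignard 1,2-addition, run with excess reagent so that reversible capture of the second aldehyde by the first alkoxide does not stall the reaction, and needing no stereocontrol because both carbinol centres are erased in step 6.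

Step 6
Reactants: 8 bis(allylic alcohol), stereoisomer mixture
Product: 9 1,1'-[4,4',5,5',6-pentakis(benzyloxy)biphenyl-2,2'-diyl]bis(prop-2-en-1-one)
Conditions: Dess–Martin periodinane (2.5 equiv), CH2Cl2, 0 °C to rt
Reagents that add atoms: none
Why: Dess–Martin oxidation converts both benzylic allylic alcohols into aryl vinyl ketones under near-neutral conditions that neither ionise the electron-rich benzylic positions nor add to the enones, the product being used at once because it is a reactive Michael acceptor.

Step 7
Reactants: 9 bis(aryl vinyl ketone)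
Product: 10 (1R,1'R)-1,1'-[4,4',5,5',6-pentakis(benzyloxy)biphenyl-2,2'-diyl]bis(prop-2-en-1-ol)
Conditions: (S)-2-methyl-CBS-oxazaborolidine (40 mol %), catecholborane (4 equiv), toluene, −78 °C; H2O
Reagents that add atoms: none
Why: Corey–Bakshi–Shibata reduction, in which each ketone binds the oxazaborolidine boron anti to its larger twisted biaryl substituent so that hydride reaches the face giving the (R)-carbinol (the sense of acetophenone to (R)-1-phenylethanol with the (S)-catalyst), catecholborane at −78 °C favouring 1,2- over 1,4-reduction and the twofold reaction draining the minor sense into separable (R,S) diastereomers.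

Step 8
Reactants: 10 (R,R)-bis(allylic alcohol)
Product: 11 (S,S)-[4,4',5,5',6-pentakis(benzyloxy)biphenyl-2,2'-diyl]bis{[(2R)-oxiran-2-yl]methanol}, erythro in both arms (C2 S, C3 R)
Conditions: Ti(OiPr)4 (40 mol %), L-(+)-DIPT (50 mol %), t-BuOOH (decane, 3 equiv), 4 Å MS, CH2Cl2, −20 °C
Reagents that add atoms: tert-butyl hydroperoxide, CC(C)(C)OO
Why: Sharpless asymmetric epoxidation in the matched sense, since with L-(+)-DIPT the (R)-1-arylallyl alcohol is the fast-reacting enantiomer and the titanium tartrate complex delivers oxygen to the vinyl face that gives the erythro epoxy alcohol, setting C3 as R in both arms and leaving any residual (S)-carbinol unit largely unreacted.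

Step 9
Reactants: 12 phloroglucinol
Product: 13 3,5-bis(benzyloxy)phenol
Conditions: BnBr (2.0 equiv), K2CO3, DMF, rt
Reagents that add atoms: benzyl bromide, BrCc1ccccc1
Why: Williamson etherification with two equivalents of benzyl bromide gives a statistical mixture from which the dibenzyl ether is separated by chromatography, the carbonate base in DMF favouring O- over C-benzylation.

Step 10
Reactants: 11 bis(erythro epoxy alcohol); 13 3,5-bis(benzyloxy)phenol (two equivalents incorporated)
Product: 14 2,2'-bis{(R)-[3,5-bis(benzyloxy)phenoxy][(2R)-oxiran-2-yl]methyl}-4,4',5,5',6-pentakis(benzyloxy)biphenyl, threo in both arms (C2 R, C3 R)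
Conditions: 13 (3 equiv), PPh3 (3 equiv), DIAD (3 equiv), toluene, 0 °C to rt
Reagents that add atoms: none
Why: Mitsunobu etherification, in which the phenoxide displaces the oxyphosphonium group from C2 by SN2 with inversion and so turns each erythro (C2 S, C3 R) unit into the threo (C2 R, C3 R) aryl ether, while the non-polar solvent, the low temperature and the electron-withdrawing oxirane next to C2 hold back ionisation.

Step 11
Reactants: 14 bis(aryl ether) bis-epoxide
Product: 15 nona-O-benzyl degalloyl theasinensin F, both C3 hydroxyls free, (2R,3R) in both flavan units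
Conditions: AuCl3 (10 mol %), AgOTf (30 mol %), ClCH2CH2Cl (0.01 M), 0 °C to rt
Reagents that add atoms: none
Why: Cationic trivalent gold generated from AuCl3 and AgOTf binds each oxirane oxygen, the ring carbon of the 3,5-bis(benzyloxy)phenoxy group next to O1 attacks the CH2 terminus C4 from the rear in an SN2-like Friedel–Crafts alkylation, and proton loss restores ring A (A') while protodemetalation frees the C3 hydroxyl. The closest known reaction is the gold-catalysed cycloalkylation of aryl glycidyl ethers, including those carrying an aryl group on the ether carbon, to 3-chromanols and 2-aryl-3-chromanols. Ring C and ring C' each close in the 6-endo-tet mode (both oxirane carbons end up in the pyran), the competing mode being 5-exo-tet attack on C3 to a 2,3-dihydrobenzofuran. No stereocentre is created, because the C3–O and C2–O1 bonds are not touched, so the threo (2R,3R) arrangement of 14 reappears as the 2,3-cis relationship in both halves. The step needs endo regioselectivity and an intact, unscrambled benzylic C2–O1 ether. These rest on the unhindered primary C4, on two equivalent ortho carbons each activated by three oxygen substituents, on the inductive deactivation of C2 by the neighbouring oxirane, and on low catalyst loading, low temperature and high dilution, the last disfavouring intermolecular alkylation.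

Step 12
Reactants: 15 nona-O-benzyl ether
Product: 16 degalloyl theasinensin F
Conditions: H2 (1 atm), Pd(OH)2/C, THF/MeOH (1:1), rt; filtration under argon
Reagents that add atoms: none
Why: Catalytic hydrogenolysis cleaves the nine O-benzyl bonds, whereas the cyclic benzylic C2–O1 bonds of flavan-3-ols are known to persist over Pd(OH)2/C at ambient pressure and no stereocentre is touched.

Compound list
1 | 3,4-bis(benzyloxy)benzaldehyde | O=Cc1ccc(OCc2ccccc2)c(OCc2ccccc2)c1 | starting material
2 | 4,5-bis(benzyloxy)-2-bromobenzaldehyde | O=Cc1cc(OCc2ccccc2)c(OCc2ccccc2)cc1Br | intermediate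
3 | 4,5-bis(benzyloxy)-2-(4,4,5,5-tetramethyl-1,3,2-dioxaborolan-2-yl)benzaldehyde | O=Cc1cc(OCc2ccccc2)c(OCc2ccccc2)cc1B1OC(C)(C)C(C)(C)O1 | intermediate
4 | 3,4,5-tris(benzyloxy)benzaldehyde | O=Cc1cc(OCc2ccccc2)c(OCc2ccccc2)c(OCc2ccccc2)c1 | starting material
5 | 3,4,5-tris(benzyloxy)-2-bromobenzaldehyde | O=Cc1cc(OCc2ccccc2)c(OCc2ccccc2)c(OCc2ccccc2)c1Br | intermediate
6 | 4,4',5,5',6-pentakis(benzyloxy)biphenyl-2,2'-dicarbaldehyde | O=Cc1cc(OCc7ccccc7)c(OCc7ccccc7)cc1-c1c(C=O)cc(OCc7ccccc7)c(OCc7ccccc7)c1OCc7ccccc7 | intermediate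
7 | vinylmagnesium bromide | C=C[Mg]Br | starting material
8 | biaryl bis(prop-2-en-1-ol), carbinol stereoisomer mixture | C=CC(O)c1cc(OCc7ccccc7)c(OCc7ccccc7)cc1-c1c(C(O)C=C)cc(OCc7ccccc7)c(OCc7ccccc7)c1OCc7ccccc7 | intermediate
9 | biaryl bis(prop-2-en-1-one) | C=CC(=O)c1cc(OCc7ccccc7)c(OCc7ccccc7)cc1-c1c(C(=O)C=C)cc(OCc7ccccc7)c(OCc7ccccc7)c1OCc7ccccc7 | intermediate
10 | (1R,1'R)-biaryl bis(prop-2-en-1-ol) | O[C@@H](c1cc(OCc7ccccc7)c(OCc7ccccc7)cc1-c1c([C@H](O)C=C)cc(OCc7ccccc7)c(OCc7ccccc7)c1OCc7ccccc7)C=C | intermediate
11 | biaryl bis(erythro epoxy alcohol), carbinol S and oxirane R in both arms | O[C@@H](c1cc(OCc7ccccc7)c(OCc7ccccc7)cc1-c1c([C@H](O)[C@H]2CO2)cc(OCc7ccccc7)c(OCc7ccccc7)c1OCc7ccccc7)[C@H]1CO1 | intermediate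
12 | phloroglucinol | Oc1cc(O)cc(O)c1 | starting material
13 | 3,5-bis(benzyloxy)phenol | Oc1cc(OCc2ccccc2)cc(OCc2ccccc2)c1 | intermediate
14 | biaryl bis{[3,5-bis(benzyloxy)phenoxy](oxiranyl)methyl} compound, C2 R and C3 R in both arms (key-step precursor) | C(c7ccccc7)Oc1cc(OCc7ccccc7)cc(c1)O[C@H](c1cc(OCc7ccccc7)c(OCc7ccccc7)cc1-c1c([C@@H](Oc2cc(OCc7ccccc7)cc(OCc7ccccc7)c2)[C@H]2CO2)cc(OCc7ccccc7)c(OCc7ccccc7)c1OCc7ccccc7)[C@H]1CO1 | intermediate
15 | nona-O-benzyl degalloyl theasinensin F (key-step product) | C(c7ccccc7)Oc1cc(OCc7ccccc7)c2c(c1)O[C@H](c1cc(OCc7ccccc7)c(OCc7ccccc7)cc1-c1c([C@H]3Oc4cc(OCc7ccccc7)cc(OCc7ccccc7)c4C[C@H]3O)cc(OCc7ccccc7)c(OCc7ccccc7)c1OCc7ccccc7)[C@H](O)C2 | intermediate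
16 | degalloyl theasinensin F | Oc1cc(O)c2c(c1)O[C@H](c1cc(O)c(O)cc1-c1c([C@H]3Oc4cc(O)cc(O)c4C[C@H]3O)cc(O)c(O)c1O)[C@H](O)C2 | target

Total step count: 12. Longest linear sequence: 10 steps (1 → 2 → 3 → 6 → 8 → 9 → 10 → 11 → 14 → 15 → 16, that is steps 1, 2, 4, 5, 6, 7, 8, 10, 11, 12).

Steps most likely to fail

Step 11.
- **What may go wrong:** The Lewis acid may ionise the benzylic C2–O1 bond, with loss of the phenol or epimerisation at C2. The oxirane may undergo Meinwald-type rearrangement, closure may go exo, or the reaction may stall after one ring closure in the crowded biaryl.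
- **Fallback:** Electrophilic substitution is replaced by an anionic Parham-type cyclialkylation that forms the same C4–C4a bonds under basic conditions. It sets out from 11 and 13 and returns at 15.
- **Sequence:** Phenol 13 is iodinated next to the hydroxyl with N-iodosuccinimide in CH2Cl2 at 0 °C to give 2-iodo-3,5-bis(benzyloxy)phenol F1. Double Mitsunobu etherification of 11 with it, under the conditions of step 10, gives the bis(2-iodoaryl ether) bis-epoxide F2. Li2NiBr4 in THF opens both oxiranes at C4 to the bis-bromohydrin F3, and Et3SiCl with imidazole gives the bis(triethylsilyl ether) F4. Iodine–magnesium exchange with Ph3MgLi in THF at low temperature, followed by warming, closes both pyrans by 6-exo-tet displacement of the primary bromides to give the bis(3-O-triethylsilyl) nona-O-benzyl ether F5. Bu4NF then frees 15.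

Step 10.
- **What may go wrong:** The activated benzylic oxyphosphonium ion, stabilised by the para alkoxy group, may ionise and erode the configuration at C2. The neighbouring carbinol may attack it and close a seven-membered cyclic ether across the biaryl. The displacement next to the biaryl axis may also be sluggish.
- **Fallback:** A base-mediated sequence of Payne rearrangement, benzylic epoxide opening and epoxide re-closure, a known way to 3-aryloxy-3-arylpropane-1,2-diol derivatives. It sets out from 11 and 13 and returns at 14.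
- **Sequence:** Compound 11 is heated with excess 13 and NaOH in dioxane/water. Payne rearrangement equilibrates each erythro terminal epoxy alcohol, with inversion at C3, with the more substituted aryl-conjugated isomer, the bis(trans-3-aryl-2,3-epoxy alcohol) F6. Phenoxide opens its benzylic carbon C2 with inversion to give the erythro bis(3-aryloxy-1,2-diol) F7 (C2 R, C3 S). TBSCl with imidazole at 0 °C silylates only the two primary hydroxyls to give the bis(primary silyl ether) F8, and MsCl with Et3N gives the bis(C3 mesylate) F9. Bu4NF unmasks the C4 alkoxides, which displace the mesylates with a second inversion at C3 to give 14.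

Step 7.
- **What may go wrong:** Facial discrimination between the twisted aryl group and the vinyl group may be poor. Conjugate reduction may compete, or the vinyl ketone may polymerise.
- **Fallback:** The oxidation and reduction pair is dropped and the tartrate catalyst selects the stereoisomer by kinetic resolution. It sets out from 8 and returns at 11, and it makes no new compound on the way.
- **Sequence:** The stereoisomer mixture 8 is treated with Ti(OiPr)4, L-(+)-DIPT and t-BuOOH over 4 Å MS in CH2Cl2 at −20 °C. Only (R)-carbinol units are epoxidised at a useful rate, so only the (R,R) isomer is carried through to 11. It is separated by chromatography from partly epoxidised and unreacted material. The price is a theoretical ceiling of one quarter of the mass.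

Further compounds
F1 | step 11 | 2-iodo-3,5-bis(benzyloxy)phenol | Oc1cc(OCc2ccccc2)cc(OCc2ccccc2)c1I
F2 | step 11 | bis(2-iodoaryl ether) bis-epoxide (14 with iodine on the ring carbon between O1 and a benzyloxy group of each phenoxy ring) | Ic1c(OCc7ccccc7)cc(OCc7ccccc7)cc1O[C@H](c1cc(OCc7ccccc7)c(OCc7ccccc7)cc1-c1c([C@@H](Oc2cc(OCc7ccccc7)cc(OCc7ccccc7)c2I)[C@H]2CO2)cc(OCc7ccccc7)c(OCc7ccccc7)c1OCc7ccccc7)[C@H]1CO1
F3 | step 11 | bis-bromohydrin (C3 hydroxyl, C4 bromide in both arms) | Ic1c(OCc7ccccc7)cc(OCc7ccccc7)cc1O[C@H](c1cc(OCc7ccccc7)c(OCc7ccccc7)cc1-c1c([C@@H](Oc2cc(OCc7ccccc7)cc(OCc7ccccc7)c2I)[C@H](O)CBr)cc(OCc7ccccc7)c(OCc7ccccc7)c1OCc7ccccc7)[C@H](O)CBr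
F4 | step 11 | bis(triethylsilyl ether) of the bis-bromohydrin | Ic1c(OCc7ccccc7)cc(OCc7ccccc7)cc1O[C@H](c1cc(OCc7ccccc7)c(OCc7ccccc7)cc1-c1c([C@@H](Oc2cc(OCc7ccccc7)cc(OCc7ccccc7)c2I)[C@H](O[Si](CC)(CC)CC)CBr)cc(OCc7ccccc7)c(OCc7ccccc7)c1OCc7ccccc7)[C@H](O[Si](CC)(CC)CC)CBr
F5 | step 11 | bis(3-O-triethylsilyl) nona-O-benzyl ether | C(c7ccccc7)Oc1cc(OCc7ccccc7)c2c(c1)O[C@H](c1cc(OCc7ccccc7)c(OCc7ccccc7)cc1-c1c([C@H]3Oc4cc(OCc7ccccc7)cc(OCc7ccccc7)c4C[C@H]3O[Si](CC)(CC)CC)cc(OCc7ccccc7)c(OCc7ccccc7)c1OCc7ccccc7)[C@H](O[Si](CC)(CC)CC)C2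
F6 | step 10 | bis(trans-3-aryl-2,3-epoxy alcohol), (2S,3S)-oxiranylmethanol in both arms | OC[C@@H]1O[C@H]1c1cc(OCc7ccccc7)c(OCc7ccccc7)cc1-c1c([C@@H]2O[C@H]2CO)cc(OCc7ccccc7)c(OCc7ccccc7)c1OCc7ccccc7
F7 | step 10 | erythro bis(3-aryloxy-1,2-diol), C2 R and C3 S in both arms | C(c7ccccc7)Oc1cc(OCc7ccccc7)cc(c1)O[C@H](c1cc(OCc7ccccc7)c(OCc7ccccc7)cc1-c1c([C@@H](Oc2cc(OCc7ccccc7)cc(OCc7ccccc7)c2)[C@@H](O)CO)cc(OCc7ccccc7)c(OCc7ccccc7)c1OCc7ccccc7)[C@@H](O)CO
F8 | step 10 | bis(primary silyl ether) (TBS on both C4 oxygens) | C(c7ccccc7)Oc1cc(OCc7ccccc7)cc(c1)O[C@H](c1cc(OCc7ccccc7)c(OCc7ccccc7)cc1-c1c([C@@H](Oc2cc(OCc7ccccc7)cc(OCc7ccccc7)c2)[C@@H](O)CO[Si](C)(C)C(C)(C)C)cc(OCc7ccccc7)c(OCc7ccccc7)c1OCc7ccccc7)[C@@H](O)CO[Si](C)(C)C(C)(C)C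
F9 | step 10 | bis(C3 mesylate) of the bis(primary silyl ether) | C(c7ccccc7)Oc1cc(OCc7ccccc7)cc(c1)O[C@H](c1cc(OCc7ccccc7)c(OCc7ccccc7)cc1-c1c([C@@H](Oc2cc(OCc7ccccc7)cc(OCc7ccccc7)c2)[C@@H](OS(C)(=O)=O)CO[Si](C)(C)C(C)(C)C)cc(OCc7ccccc7)c(OCc7ccccc7)c1OCc7ccccc7)[C@@H](OS(C)(=O)=O)CO[Si](C)(C)C(C)(C)C
F0 | step 7 | none | none
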